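The flask is charged and reacts like this:

left-handed substrate 0.50 M; reagent 1.50 M; free catalyst 10 mM; impurity 14 mM; right-handed substrate 0.50 M

    reagent + free catalyst + left-handed substrate → free catalyst + left-handed product (k1 = 11 M⁻² s⁻¹)
    reagent + free catalyst + right-handed substrate → free catalyst + right-handed product (k2 = 3.5 M⁻² s⁻¹)
    free catalyst + impurity → spent catalyst (k3 = 180 M⁻¹ s⁻¹)

- the form that holds most of the catalyst when 5.0% of the left-handed substrate and right-handed substrate together are converted (free catalyst / spent catalyst)
- its share of the catalyst then
- apparent order in reagent when 5.0% of the left-handed substrate and right-handed substrate together are converted (percent change of the rate of making left-handed product for one percent more reagent charged)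

**What do you count first?** Not seconds. The two making steps and the poisoning step each carry free catalyst as a factor, so it cancels when one step's progress is divided by another's.

**And what is left?** Hold reagent and substrates at their charge. The logarithm of the impurity then falls in step with the fraction of substrates converted, by a factor ρ. This is the poisoning constant divided by the mean of the two making constants and by the charged reagent: 16.6, the exchange rate.

**At 5.0% conversion?** The impurity stands at 43.7% of its charge. Each impurity lost takes one catalyst with it, so the larger part is spent catalyst, with a share of 78.8%.

**But reagent and substrates fall. What then?** Then ρ grows as the run goes on, so I take reagent and substrates at the middle of the stretch, each substrate falling in the ratio of its constant: ρ becomes 17.4. The impurity then stands at 41.9% of its charge, and spent catalyst holds 81.3% of the catalyst.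

**The order in reagent, read at that same conversion?** One percent more reagent lowers ρ by one percent, so more impurity stands at that conversion. Free catalyst is the impurity minus a fixed difference, here 1.87 mM, and a small difference moves steeply. Adding the plain first power of reagent gives 3.73.

**Where does it stop?** There is more impurity than catalyst, so free catalyst goes first, with the impurity down to 28.6% of its charge. Through the corrected ρ, that puts the stop near 7.21% conversion.

The forecast said spent catalyst at 81% (78% to 84%) and an order of 3.8 (3.3 to 4.3), since “more reagent gets there sooner, while more catalyst is still alive”.

The flask gives spent catalyst at 81.3%, free catalyst at 18.7%, and an order of 3.8. At the charge, each free catalyst makes product at 10.9 s⁻¹ and is lost to impurity at 2.5 s⁻¹, so making is faster by a factor of 4.32. That factor, the substrates' charge over ρ times the impurity's charge, 4.32, belongs to the charge, and the impurity is down to 47.7% of its charge at 0.800 s. Watch the early part: right-handed product has 60% of its turnover behind it at 0.800 s. At 8.00 s free catalyst is 0.0902%, impurity 28.6% of its charge, and the two products together 7.04% of the substrates charged.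

All constants belong to no real substance; the run is a simulation.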